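**Plan**
- Retrosynthesis: remove the C8 acyl group; take the three exocyclic methylenes (C1=C2, C4=C3, C11=C13) back to an aldehyde, an acetyl group and the lactone α-CH2; open the lactone at O6–C12 and cut C7–C11 (acetate alkylation).
- What is left is ring C5–C10, in which C6 and C8 carry oxygen, C7 lies between them and quaternary C10 is β to both, with a carboxyl carbon on C5. This is a 5,5-disubstituted cyclohexane-1,3-dione 4-carboxylate, cut at C5–C10 (Michael) and C6–C7 (Dieckmann) into a malonate and an acyclic β,β-disubstituted enone.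
- Forward: olefination to the enone; asymmetric Michael/Dieckmann closes the only carbocycle; carbonyl transposition, C7 alkylation, epoxidation/reductive opening (O6), C8 reduction; lactone onto O6; three methylenations; esterification with a separately made acid.
- Stereochemistry: C10 from the chiral amine catalyst; C5 by equilibration trans to the acetal; O6 by epoxidation anti to the C5 ester; C7 by equilibration next to the C8 ketone; C8 by thermodynamic electron-transfer reduction; side-chain geometry from syn-hydrostannation.

Key step: step 2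

Remark: ring carbons keep the elemanolide numbers C5–C10 in every intermediate (C10 quaternary, C5 bearing the C4 substituent, C6 and C8 oxygenated, C7 between them); β is the face of the C10 methyl group.
Remark: the target SMILES is read as the 8α-acyloxy trans-6α,12-lactone with 5β-isopropenyl, 10α-vinyl and 10β-methyl groups; every ring substituent except the C10 methyl is equatorial.
Remark: the malonate is used as its tert-butyl methyl ester so that the ester left on C5 can later be cleaved together with the side-chain ester.

**Route**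

Step 1
Reactants: 1 1,1-dimethoxypropan-2-one; 2 dimethyl (2-oxopropyl)phosphonate
Product: 3 (E)-5,5-dimethoxy-4-methylpent-3-en-2-one
Conditions: NaH, THF, 0 °C → 60 °C
Reagents that add atoms: none
Why: Horner–Wadsworth–Emmons olefination of an activated α,α-dialkoxy ketone, in which reversible addition and elimination should place the acetyl group trans to the larger dimethoxymethyl group; any (Z)-isomer is removed because the alkene geometry decides which face the catalyst of step 2 sees.

Step 2
Reactants: 3 (E)-5,5-dimethoxy-4-methylpent-3-en-2-one; 4 tert-butyl methyl malonate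
Product: 6 tert-butyl (1R,2S)-2-(dimethoxymethyl)-2-methyl-4,6-dioxocyclohexane-1-carboxylate, via Michael adduct 5 (not isolated)
Conditions: 9-amino-9-deoxy-epi-quinidine or 9-amino-9-deoxy-epi-quinine (20 mol%, whichever pseudo-enantiomer delivers the (2S)-adduct 5), PhCO2H (40 mol%), toluene, 9 kbar, 50 °C; then NaOMe, MeOH, 0 °C → rt; aq. HCl
Reagents that add atoms: none
Why: Proposed new method: the primary amine condenses with the ketone of 3 to an iminium ion and its protonated quinuclidine holds the malonate, which adds to one face of the geometrically defined (E)-alkene at C10 (Michael step, C5–C10); the closest known reactions are primary-amine-catalysed additions of malonates and nitroalkanes to β,β-disubstituted enones under pressure and the racemic alkoxide-mediated annulation of such enones with malonates. After hydrolysis of the iminium ion, methoxide generates the methyl ketone enolate at C7, which attacks the methyl ester in a 6-exo-trig Dieckmann-type acyl substitution (C6–C7) and expels methoxide, and deprotonation of the acidic 1,3-dione makes the closure irreversible. C10 is controlled by the catalyst, whereas C5 is a labile β-keto ester centre that is settled in step 5. The step needs site selectivity twice: of the two ketone enolates only the one at the methyl group can reach an ester through a six-membered transition state, and of the two esters the tert-butyl one is too hindered to be attacked, so it stays on C5. Holding the malonate as its anion during ring closure disfavours retro-Michael fragmentation and with it loss of the C10 configuration.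

Step 3
Reactants: 6 tert-butyl (1R,2S)-2-(dimethoxymethyl)-2-methyl-4,6-dioxocyclohexane-1-carboxylate
Product: 7 tert-butyl 6-(dimethoxymethyl)-4-methoxy-6-methyl-2-oxocyclohex-3-ene-1-carboxylate (methyl enol ether at C8; C6 ketone)
Conditions: HC(OMe)3, MeOH, camphorsulfonic acid (cat.), rt
Reagents that add atoms: trimethyl orthoformate, COC(OC)OC
Why: Acid-catalysed enol etherification of the 1,3-dione under equilibrium control (vinylogous ester formation) should put the methoxy group on O8, the oxygen remote from the C5 ester and the quaternary C10, leaving C6 as the ketone, while the dimethyl acetal only exchanges with the medium and no stereocentre is formed.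

Step 4
Reactants: 7 tert-butyl 6-(dimethoxymethyl)-4-methoxy-6-methyl-2-oxocyclohex-3-ene-1-carboxylate
Product: 9 tert-butyl 6-(dimethoxymethyl)-6-methyl-4-oxocyclohex-2-ene-1-carboxylate (C8 ketone; C6=C7), via allylic alcohol 8 (not isolated)
Conditions: NaBH4, CeCl3·7H2O, MeOH, −20 °C; then 0.1 M aq. oxalic acid, THF, 0 °C
Reagents that add atoms: water, O
Why: Luche 1,2-reduction of the vinylogous ester carbonyl, then acid-induced ionisation of the allylic alcohol with hydrolysis of the enol ether (Stork–Danheiser transposition), moves the carbonyl to C8 and leaves the C6=C7 alkene, so the C6 carbinol centre of 8 is destroyed again and its configuration is irrelevant; the acid is kept weak and cold to spare the acetal and the tert-butyl ester.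

Step 5
Reactants: 9 tert-butyl 6-(dimethoxymethyl)-6-methyl-4-oxocyclohex-2-ene-1-carboxylate; 10 tert-butyl bromoacetate
Product: 11 tert-butyl 3-(2-tert-butoxy-2-oxoethyl)-6-(dimethoxymethyl)-6-methyl-4-oxocyclohex-2-ene-1-carboxylate (5β-ester trans to the dimethoxymethyl group)
Conditions: KOtBu, tBuOH/THF, 0 °C → rt
Reagents that add atoms: none
Why: Under equilibrating base the most acidic proton, C5–H (α to the ester and γ to the enone), is removed and the extended enolate is alkylated at its α-carbon C7 (vinylogous enolate α-alkylation); base-mediated return of the alkene into conjugation then reprotonates C5 under thermodynamic control, where the ester should settle trans to the dimethoxymethyl group (anti to it in the pseudo-diaxial half-chair and gauche only to the methyl group).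

Step 6
Reactants: 11 tert-butyl 3-(2-tert-butoxy-2-oxoethyl)-6-(dimethoxymethyl)-6-methyl-4-oxocyclohex-2-ene-1-carboxylate
Product: 12 tert-butyl 1-(2-tert-butoxy-2-oxoethyl)-4-(dimethoxymethyl)-4-methyl-2-oxo-7-oxabicyclo[4.1.0]heptane-5-carboxylate (6α,7α-epoxide)
Conditions: 30% aq. H2O2, LiOH (cat.), MeOH, 0 °C
Reagents that add atoms: hydrogen peroxide, OO
Why: Weitz–Scheffer nucleophilic epoxidation, in which hydroperoxide adds to C6 anti to the pseudoaxial C5 ester (the usual trans course for 4-substituted cyclohexenones) and the enolate closes the oxirane on the same face, which sets the C6 oxygen α (trans to the C5 ester, cis to the dimethoxymethyl group) and leaves the C7 side chain β.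

Step 7
Reactants: 12 the 6α,7α-epoxy ketone
Product: 13 tert-butyl 3-(2-tert-butoxy-2-oxoethyl)-6-(dimethoxymethyl)-2-hydroxy-6-methyl-4-oxocyclohexane-1-carboxylate (6α-hydroxy; 7β-side chain; 5β-ester)
Conditions: SmI2, THF/MeOH, −90 °C; then Et3N (cat.), CH2Cl2, rt
Reagents that add atoms: none
Why: SmI2 reduces the ketone to its ketyl and cleaves the adjacent Cα–O bond (reductive opening of an α,β-epoxy ketone to the aldol), so the C6–O bond and its α configuration are untouched, and C7, now α to the C8 ketone, is equilibrated by the amine to the equatorial β position trans to the C6 hydroxyl.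

Step 8
Reactants: 13 the 6α-hydroxy C8 ketone
Product: 14 tert-butyl 3-(2-tert-butoxy-2-oxoethyl)-6-(dimethoxymethyl)-2,4-dihydroxy-6-methylcyclohexane-1-carboxylate (6α,8α-diol)
Conditions: SmI2, H2O, THF, 0 °C
Reagents that add atoms: none
Why: Electron-transfer reduction of the ketone by SmI2/H2O proceeds through a carbinyl organosamarium that is protonated to the more stable alcohol, as in dissolving-metal reductions; here that is the equatorial 8α-ol, which avoids the 1,3-diaxial contact with the C10 methyl group, while the tert-butyl esters and the acetal are inert.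

Step 9
Reactants: 14 the 6α,8α-diol
Product: 15 tert-butyl 3-(2-tert-butoxy-2-oxoethyl)-4-[(tert-butyldiphenylsilyl)oxy]-6-(dimethoxymethyl)-2-hydroxy-6-methylcyclohexane-1-carboxylate (8α-silyl ether; free 6α-hydroxyl)
Conditions: tBuPh2SiCl, imidazole, DMF, 0 °C → rt
Reagents that add atoms: tert-butyl(chloro)diphenylsilane, CC(C)(C)[Si](Cl)(c1ccccc1)c1ccccc1
Why: Steric discrimination in silylation: O8 has the unsubstituted C9 as neighbour whereas O6 is flanked by the substituted C5 and C7, so the bulky chlorosilane should react at O8 only, protecting it for the rest of the route and leaving O6 free for the lactone.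

Step 10
Reactants: 15 the 8α-silyl ether
Product: 16 4-[(tert-butyldiphenylsilyl)oxy]-6-formyl-6-methyl-2-oxooctahydro-1-benzofuran-7-carboxylic acid (trans-fused 6α,12-lactone; 8α-silyloxy; 5β-carboxylic acid; 10α-formyl)
Conditions: CF3CO2H/CH2Cl2 (1:3), H2O (5 equiv), 0 °C → rt
Reagents that add atoms: water, O
Why: Acidolysis cleaves both tert-butyl esters with loss of 2-methylpropene, the C7 acetic acid closes the γ-lactone onto O6, the only free hydroxyl (trans-diequatorial partners, hence the trans-fused lactone), and the dimethyl acetal is hydrolysed to the aldehyde, whereas the C5 acid cannot lactonise and the tert-butyldiphenylsilyl ether survives the acid.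

Step 11
Reactants: 16 the lactone aldehyde acid
Product: 18 7-acetyl-4-[(tert-butyldiphenylsilyl)oxy]-6-methyl-2-oxooctahydro-1-benzofuran-6-carbaldehyde (5β-acetyl), via acid chloride 17 (not isolated)
Conditions: (COCl)2, DMF (cat.), CH2Cl2, 0 °C → rt; then MeZnCl, Pd(PPh3)4 (5 mol%), THF, 0 °C → rt
Reagents that add atoms: methylzinc chloride, C[Zn]Cl
Why: Conversion of the acid into its chloride and palladium-catalysed Negishi acylation with MeZnCl give the methyl ketone, the organozinc reagent being too unreactive to add to the aldehyde, the lactone or the new ketone, and C5 stays equatorial.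

Step 12
Reactants: 18 the keto aldehyde
Product: 19 4-[(tert-butyldiphenylsilyl)oxy]-6-ethenyl-6-methyl-7-(prop-1-en-2-yl)hexahydro-1-benzofuran-2(3H)-one (10α-vinyl; 5β-isopropenyl)
Conditions: Zn, CH2Br2, TiCl4, THF/CH2Cl2, 0 °C → rt
Reagents that add atoms: dibromomethane, BrCBr
Why: Lombardo methylenation with the gem-dizinc/titanium reagent converts the aldehyde into the C10 vinyl group and the hindered methyl ketone into the C5 isopropenyl group under non-basic conditions, so the β-acyloxy ketone neither epimerises at C5 nor eliminates and the lactone carbonyl is not attacked.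

Step 13
Reactants: 19 the saturated lactone
Product: 23 4-[(tert-butyldiphenylsilyl)oxy]-6-ethenyl-6-methyl-3-methylidene-7-(prop-1-en-2-yl)hexahydro-1-benzofuran-2(3H)-one, via lithium enolate 20 (not isolated), via Mannich base 21 (not isolated), via methiodide 22 (not isolated)
Conditions: LiN(iPr)2, THF, −78 °C; CH2=NMe2+ I−, −78 °C → rt; MeI, MeOH, rt; aq. NaHCO3, CH2Cl2, rt
Reagents that add atoms: N,N-dimethylmethyleneiminium iodide, C=[N+](C)C.[I-]
Why: α-Methylenation of the lactone by Mannich reaction of its lithium enolate with the iminium salt, N-methylation and Hofmann-type elimination; the lactone is the only enolisable carbonyl group left and the transient C11 stereocentre becomes sp2.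

Step 14
Reactants: 23 the silylated α-methylene lactone
Product: 24 6-ethenyl-4-hydroxy-6-methyl-3-methylidene-7-(prop-1-en-2-yl)hexahydro-1-benzofuran-2(3H)-one (8α-hydroxy trans-6α,12-lactone)
Conditions: HF·pyridine, THF, 0 °C → rt
Reagents that add atoms: none
Why: Fluoride-mediated cleavage of the silyl ether under acidic conditions, which avoid conjugate addition to the α-methylene lactone and do not affect C8.

Step 15
Reactants: 25 but-2-yne-1,4-diol
Product: 26 (E)-2-(tributylstannyl)but-2-ene-1,4-diol
Conditions: Bu3SnH, PdCl2(PPh3)2 (2 mol%), THF, rt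
Reagents that add atoms: tributyltin hydride, CCCC[SnH](CCCC)CCCC
Why: Palladium-catalysed hydrostannation adds H and SnBu3 syn across the symmetrical alkyne, so the two hydroxymethyl groups end cis on the alkene, which is the geometry of the side chain.

Step 16
Reactants: 26 (E)-2-(tributylstannyl)but-2-ene-1,4-diol
Product: 27 tributyl(2,2-dimethyl-4,7-dihydro-1,3-dioxepin-5-yl)stannane
Conditions: Me2C(OMe)2, pyridinium p-toluenesulfonate (cat.), CH2Cl2, rt
Reagents that add atoms: 2,2-dimethoxypropane, COC(C)(C)OC
Why: Acid-catalysed transacetalisation closes the seven-membered acetonide, which only the cis-diol can form, and masks both hydroxyls as an acid-labile, base-stable group.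

Step 17
Reactants: 27 tributyl(2,2-dimethyl-4,7-dihydro-1,3-dioxepin-5-yl)stannane
Product: 29 2,2-dimethyl-4,7-dihydro-1,3-dioxepine-5-carboxylic acid, via vinyllithium 28 (not isolated)
Conditions: n-BuLi, THF, −78 °C; CO2; cold dilute HCl to pH 4
Reagents that add atoms: carbon dioxide, O=C=O
Why: Tin–lithium exchange gives the vinyllithium with retention of alkene geometry and carboxylation with CO2 gives the acid, in which the carboxyl group is trans to the ring CH2O group on the neighbouring alkene carbon, that is the protected (E)-acid.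

Step 18
Reactants: 24 the 8α-alcohol; 29 2,2-dimethyl-4,7-dihydro-1,3-dioxepine-5-carboxylic acid
Product: 31 the 8α-(2,2-dimethyl-4,7-dihydro-1,3-dioxepine-5-carboxylate) of 24, via mixed anhydride 30 (not isolated)
Conditions: 2,4,6-Cl3C6H2COCl, Et3N, THF, rt; then 24, 4-(dimethylamino)pyridine, toluene, rt → 40 °C
Reagents that add atoms: none
Why: Yamaguchi esterification through the mixed 2,4,6-trichlorobenzoic anhydride acylates the hindered equatorial C8 hydroxyl at oxygen, so C8 keeps its α configuration and the alkene geometry of the acid is unchanged.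

Step 19
Reactants: 31 the acetonide-protected ester
Product: 32 CNP0309506.1 (target)
Conditions: AcOH/H2O/THF (3:1:1), rt
Reagents that add atoms: none
Why: Mild aqueous acid hydrolyses the seven-membered acetonide of the allylic diol without touching the two ester linkages, the α-methylene lactone or the alkenes.

**Compound list**

1 | 1,1-dimethoxypropan-2-one | CC(=O)C(OC)OC | starting material
2 | dimethyl (2-oxopropyl)phosphonate | CC(=O)CP(=O)(OC)OC | starting material
3 | (E)-5,5-dimethoxy-4-methylpent-3-en-2-one | CC(=O)/C=C(\C)C(OC)OC | intermediate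
4 | tert-butyl methyl malonate | COC(=O)CC(=O)OC(C)(C)C | starting material
5 | 1-tert-butyl 3-methyl 2-[(2S)-1,1-dimethoxy-2-methyl-4-oxopentan-2-yl]propanedioate (malonate carbon epimerising) | COC(OC)[C@@](C)(CC(C)=O)C(C(=O)OC)C(=O)OC(C)(C)C | intermediate (not isolated)
6 | tert-butyl (1R,2S)-2-(dimethoxymethyl)-2-methyl-4,6-dioxocyclohexane-1-carboxylate (enolised 1,3-dione; 5β-ester, 10α-dimethoxymethyl) | COC(OC)[C@@]1(C)CC(=O)CC(=O)[C@@H]1C(=O)OC(C)(C)C | intermediate
7 | tert-butyl 6-(dimethoxymethyl)-4-methoxy-6-methyl-2-oxocyclohex-3-ene-1-carboxylate (C8 methyl enol ether; 5β-ester, 10α-dimethoxymethyl) | COC(OC)[C@@]1(C)CC(OC)=CC(=O)[C@@H]1C(=O)OC(C)(C)C | intermediate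
8 | tert-butyl 6-(dimethoxymethyl)-2-hydroxy-4-methoxy-6-methylcyclohex-3-ene-1-carboxylate (allylic alcohol, both C6 epimers) | COC(OC)[C@@]1(C)CC(OC)=CC(O)[C@@H]1C(=O)OC(C)(C)C | intermediate (not isolated)
9 | tert-butyl 6-(dimethoxymethyl)-6-methyl-4-oxocyclohex-2-ene-1-carboxylate (C8 ketone, C6=C7; 5β-ester) | COC(OC)[C@@]1(C)CC(=O)C=C[C@@H]1C(=O)OC(C)(C)C | intermediate
10 | tert-butyl bromoacetate | BrCC(=O)OC(C)(C)C | starting material
11 | tert-butyl 3-(2-tert-butoxy-2-oxoethyl)-6-(dimethoxymethyl)-6-methyl-4-oxocyclohex-2-ene-1-carboxylate (5β-ester) | COC(OC)[C@@]1(C)CC(=O)C(CC(=O)OC(C)(C)C)=C[C@@H]1C(=O)OC(C)(C)C | intermediate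
12 | tert-butyl 1-(2-tert-butoxy-2-oxoethyl)-4-(dimethoxymethyl)-4-methyl-2-oxo-7-oxabicyclo[4.1.0]heptane-5-carboxylate (6α,7α-epoxide; 5β-ester) | COC(OC)[C@@]1(C)CC(=O)[C@@]2(CC(=O)OC(C)(C)C)O[C@H]2[C@@H]1C(=O)OC(C)(C)C | intermediate
13 | tert-butyl 3-(2-tert-butoxy-2-oxoethyl)-6-(dimethoxymethyl)-2-hydroxy-6-methyl-4-oxocyclohexane-1-carboxylate (6α-OH, 7β-side chain, 5β-ester) | COC(OC)[C@@]1(C)CC(=O)[C@H](CC(=O)OC(C)(C)C)[C@@H](O)[C@@H]1C(=O)OC(C)(C)C | intermediate
14 | tert-butyl 3-(2-tert-butoxy-2-oxoethyl)-6-(dimethoxymethyl)-2,4-dihydroxy-6-methylcyclohexane-1-carboxylate (6α,8α-diol) | COC(OC)[C@@]1(C)C[C@@H](O)[C@H](CC(=O)OC(C)(C)C)[C@@H](O)[C@@H]1C(=O)OC(C)(C)C | intermediate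
15 | tert-butyl 3-(2-tert-butoxy-2-oxoethyl)-4-[(tert-butyldiphenylsilyl)oxy]-6-(dimethoxymethyl)-2-hydroxy-6-methylcyclohexane-1-carboxylate (8α-silyl ether, 6α-OH) | COC(OC)[C@@]1(C)C[C@@H](O[Si](c2ccccc2)(c2ccccc2)C(C)(C)C)[C@H](CC(=O)OC(C)(C)C)[C@@H](O)[C@@H]1C(=O)OC(C)(C)C | intermediate
16 | 4-[(tert-butyldiphenylsilyl)oxy]-6-formyl-6-methyl-2-oxooctahydro-1-benzofuran-7-carboxylic acid (trans-fused 6α,12-lactone; 8α-silyloxy, 5β-CO2H, 10α-CHO) | O=C[C@@]1(C)C[C@@H](O[Si](c3ccccc3)(c3ccccc3)C(C)(C)C)[C@@H]2CC(=O)O[C@H]2[C@@H]1C(=O)O | intermediate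
17 | 4-[(tert-butyldiphenylsilyl)oxy]-6-formyl-6-methyl-2-oxooctahydro-1-benzofuran-7-carbonyl chloride | O=C[C@@]1(C)C[C@@H](O[Si](c3ccccc3)(c3ccccc3)C(C)(C)C)[C@@H]2CC(=O)O[C@H]2[C@@H]1C(Cl)=O | intermediate (not isolated)
18 | 7-acetyl-4-[(tert-butyldiphenylsilyl)oxy]-6-methyl-2-oxooctahydro-1-benzofuran-6-carbaldehyde (5β-acetyl, 10α-CHO) | O=C[C@@]1(C)C[C@@H](O[Si](c3ccccc3)(c3ccccc3)C(C)(C)C)[C@@H]2CC(=O)O[C@H]2[C@@H]1C(C)=O | intermediate
19 | 4-[(tert-butyldiphenylsilyl)oxy]-6-ethenyl-6-methyl-7-(prop-1-en-2-yl)hexahydro-1-benzofuran-2(3H)-one | C=C[C@@]1(C)C[C@@H](O[Si](c3ccccc3)(c3ccccc3)C(C)(C)C)[C@@H]2CC(=O)O[C@H]2[C@@H]1C(C)=C | intermediate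
20 | lithium enolate of 19 | C=C[C@@]1(C)C[C@@H](O[Si](c3ccccc3)(c3ccccc3)C(C)(C)C)[C@@H]2C=C(O[Li])O[C@H]2[C@@H]1C(C)=C | intermediate (not isolated)
21 | 3-[(dimethylamino)methyl] derivative of 19 (C11 epimers) | C=C[C@@]1(C)C[C@@H](O[Si](c3ccccc3)(c3ccccc3)C(C)(C)C)[C@@H]2C(CN(C)C)C(=O)O[C@H]2[C@@H]1C(C)=C | intermediate (not isolated)
22 | trimethylammonium iodide of 21 | C=C[C@@]1(C)C[C@@H](O[Si](c3ccccc3)(c3ccccc3)C(C)(C)C)[C@@H]2C(C[N+](C)(C)C)C(=O)O[C@H]2[C@@H]1C(C)=C.[I-] | intermediate (not isolated)
23 | 4-[(tert-butyldiphenylsilyl)oxy]-6-ethenyl-6-methyl-3-methylidene-7-(prop-1-en-2-yl)hexahydro-1-benzofuran-2(3H)-one | C=C[C@@]1(C)C[C@@H](O[Si](c3ccccc3)(c3ccccc3)C(C)(C)C)[C@@H]2C(=C)C(=O)O[C@H]2[C@@H]1C(C)=C | intermediate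
24 | 6-ethenyl-4-hydroxy-6-methyl-3-methylidene-7-(prop-1-en-2-yl)hexahydro-1-benzofuran-2(3H)-one (8α-hydroxy trans-6α,12-lactone) | C=C[C@@]1(C)C[C@@H](O)[C@@H]2C(=C)C(=O)O[C@H]2[C@@H]1C(C)=C | intermediate
25 | but-2-yne-1,4-diol | OCC#CCO | starting material
26 | (E)-2-(tributylstannyl)but-2-ene-1,4-diol | OC/C(=C\CO)[Sn](CCCC)(CCCC)CCCC | intermediate
27 | tributyl(2,2-dimethyl-4,7-dihydro-1,3-dioxepin-5-yl)stannane | CC1(C)OCC=C(CO1)[Sn](CCCC)(CCCC)CCCC | intermediate
28 | (2,2-dimethyl-4,7-dihydro-1,3-dioxepin-5-yl)lithium | [Li]C1=CCOC(C)(C)OC1 | intermediate (not isolated)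
29 | 2,2-dimethyl-4,7-dihydro-1,3-dioxepine-5-carboxylic acid | CC1(C)OCC=C(CO1)C(O)=O | intermediate
30 | mixed anhydride of 29 with 2,4,6-trichlorobenzoic acid | CC1(C)OCC=C(CO1)C(=O)OC(=O)c1c(Cl)cc(Cl)cc1Cl | intermediate (not isolated)
31 | 8α-(2,2-dimethyl-4,7-dihydro-1,3-dioxepine-5-carboxylate) of 24 | C=C[C@@]1(C)C[C@@H](OC(=O)C3=CCOC(C)(C)OC3)[C@@H]2C(=C)C(=O)O[C@H]2[C@@H]1C(C)=C | intermediate
32 | CNP0309506.1: 8α-[(E)-4-hydroxy-2-(hydroxymethyl)but-2-enoyl] ester of 24 | C=C[C@@]1(C)C[C@@H](OC(=O)/C(=C/CO)CO)[C@@H]2C(=C)C(=O)O[C@H]2[C@@H]1C(=C)C | target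

**Step count**

Total: 19 steps. Longest linear sequence: 16 steps (steps 1–14, 18 and 19); steps 15–17 make the side-chain acid.

**Steps most likely to fail**

1. Step 2 (proposed new method). What may go wrong: slow or poorly face-selective conjugate addition at the hindered β-carbon, and loss of the C10 configuration through retro-Michael fragmentation and re-addition while the ring closes. Fallback with known chemistry, setting out from 3 and 4 and returning at 6: the two are combined with NaOMe in MeOH, the classical alkoxide-mediated annulation of β,β-disubstituted enones with malonates. This gives the racemic adduct, that is 5 together with its mirror image, the (2R)-adduct F1, and from it the racemic dione, 6 together with the (1S,2R)-dione F2. The dione is a vinylogous acid and is resolved classically by crystallising its salt with 1-phenylethylamine, the 1-phenylethylammonium enolate of 6 F3 (the amine enantiomer that makes this salt the less soluble diastereomer is the one taken); dilute acid then liberates 6.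

2. Step 6. What may go wrong: poor facial selectivity in the peroxide addition, either because C5 has not equilibrated cleanly trans to the acetal in step 5 or because the C10 substituents override the directing effect of the C5 ester; this would feed the C10-epimeric series. Fallback, setting out from 11 and returning at 13: copper-catalysed enantioselective conjugate borylation (CuCl, NaOtBu, a chiral ferrocenyl bisphosphine, B2pin2, MeOH, THF). Here the catalyst rather than the substrate chooses the C6 face while the base-labile C5 centre equilibrates and reacts through its trans epimer, to give the 6α-boryl ketone F4. NaBO3·4H2O then oxidises the C–B bond with retention and delivers 13 directly, so that 12 is bypassed.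

3. Step 8. What may go wrong: incomplete equatorial selectivity, for instance kinetic protonation or chelation of samarium by the 6-hydroxyl steering the reduction toward the axial alcohol. Fallback, setting out from 13 and returning at 14: LiBH(sBu)3 in THF at −78 °C attacks from the equatorial direction, the open one next to the axial C10 methyl group, and should give the axial 8β-alcohol F5. Mitsunobu inversion (PPh3, diisopropyl azodicarboxylate, 4-nitrobenzoic acid) at this less hindered hydroxyl gives the 8α-(4-nitrobenzoate) F6, and K2CO3 in MeOH removes the ester to return 14.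

**Further compounds**

F1 | step 2 | 1-tert-butyl 3-methyl 2-[(2R)-1,1-dimethoxy-2-methyl-4-oxopentan-2-yl]propanedioate (enantiomer of 5) | COC(OC)[C@](C)(CC(C)=O)C(C(=O)OC)C(=O)OC(C)(C)C
F2 | step 2 | tert-butyl (1S,2R)-2-(dimethoxymethyl)-2-methyl-4,6-dioxocyclohexane-1-carboxylate (enantiomer of 6) | COC(OC)[C@]1(C)CC(=O)CC(=O)[C@H]1C(=O)OC(C)(C)C
F3 | step 2 | 1-phenylethylammonium enolate of 6 (single diastereomer; the SMILES omits the configuration of the amine) | COC(OC)[C@@]1(C)CC([O-])=CC(=O)[C@@H]1C(=O)OC(C)(C)C.CC([NH3+])c1ccccc1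
F4 | step 6 | tert-butyl 3-(2-tert-butoxy-2-oxoethyl)-6-(dimethoxymethyl)-6-methyl-4-oxo-2-(4,4,5,5-tetramethyl-1,3,2-dioxaborolan-2-yl)cyclohexane-1-carboxylate (6α-boryl, 7β-side chain) | COC(OC)[C@@]1(C)CC(=O)[C@H](CC(=O)OC(C)(C)C)[C@@H](B2OC(C)(C)C(C)(C)O2)[C@@H]1C(=O)OC(C)(C)C
F5 | step 8 | 8β-epimer of 14 (6α,8β-diol) | COC(OC)[C@@]1(C)C[C@H](O)[C@H](CC(=O)OC(C)(C)C)[C@@H](O)[C@@H]1C(=O)OC(C)(C)C
F6 | step 8 | 8α-(4-nitrobenzoate) of 14 | COC(OC)[C@@]1(C)C[C@@H](OC(=O)c2ccc(cc2)[N+](=O)[O-])[C@H](CC(=O)OC(C)(C)C)[C@@H](O)[C@@H]1C(=O)OC(C)(C)C
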